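## Retrosynthetic overview

1. Locants are those of the target name (…hexahydro‑1H‑indene‑4‑carboxylic acid): C2 is the ketone carbon, C4 (Et, CO2H) and C5 (Et, styryl) are the quaternary carbons, C6=C7(CH3) is the ring alkene, and C3a/C7a are the trans ring fusion.
2. Enabling feature: HO2C–C4–C5–CH=CH–Ph is a γ,δ‑unsaturated acid, so C4–C5 is a Claisen bond with the styryl C=C as the shifted alkene. In addition, vinylic C7 is six atoms from C7a around the cyclohexene and, through C1, 1,5 to the carbonyl carbon C2. A vinyl radical at C7 can therefore close the cyclohexene at C7a, and the C1 radical it leaves can close the cyclopentanone on a nitrile carbon (C2).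
3. Disconnections: C4–C5 (Ireland–Claisen shift of ester 16), then C7–C7a and C1–C2 (radical 6‑exo/5‑exo cascade in the same flask), and the ester C–O bond (acid 9 + alcohol 15). The cyclohexene forms first and the cyclopentanone second, both after the two quaternary carbons.
4. Acid 9 (fixes C3a) comes from (R)‑but‑3‑en‑2‑ol by cross‑metathesis and Johnson–Claisen rearrangement. Alcohol 15 (its carbinol centre relays chirality to C4 and C5) comes from (R)‑1‑phenylprop‑2‑en‑1‑ol by cross‑metathesis and iodo‑olefination.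
5. C1 and C3 are set last by equilibration next to the ketone.

Key step: step 10

Assumption: both allylic alcohols 3 and 10 are bought as single enantiomers; the centres α to the ester, nitrile and ketone that are erased or equilibrated later are carried as mixtures.

## Route

Step 1
Reactants: 1 but‑3‑enenitrile
Product: 2 2‑ethylbut‑3‑enenitrile (racemic)
Conditions: LiN(i‑Pr)2, THF, −78 °C; EtI, −78 → 0 °C
Reagents that add atoms: iodoethane, CCI
Why: α‑Alkylation of the delocalised lithiated allyl cyanide should occur at the α‑carbon and give the deconjugated nitrile; the new centre is racemic and is equilibrated later next to the ketone.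

Step 2
Reactants: 2 2‑ethylbut‑3‑enenitrile; 3 (R)‑but‑3‑en‑2‑ol
Product: 4 (3E,5R)‑2‑ethyl‑5‑hydroxyhex‑3‑enenitrile
Conditions: second‑generation Hoveyda–Grubbs catalyst [RuCl2(H2IMes)(=CHC6H4‑2‑Oi‑Pr)] (5 mol %), CH2Cl2, 40 °C, excess 2
Reagents that add atoms: none
Why: Olefin cross‑metathesis should join the two terminal alkenes with loss of ethene and thermodynamic preference for the (E)‑alkene, leaving the carbinol centre of 3 untouched.

Step 3
Reactants: 4 (3E,5R)‑2‑ethyl‑5‑hydroxyhex‑3‑enenitrile; 5 trimethyl orthobutyrate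
Product: 8 methyl (3R,4E)‑3‑(1‑cyanopropyl)‑2‑ethylhex‑4‑enoate, via mixed orthoester 6 (not isolated), via ketene acetal 7 (not isolated)
Conditions: EtCO2H (cat.), 135 °C, MeOH distilled off
Reagents that add atoms: none
Why: In the Johnson–Claisen rearrangement the ketene acetal should react through a chair with the carbinol methyl group equatorial, so the (R)‑carbinol is transferred across the (E)‑alkene to the new (R)‑centre (future C3a) and the new propenyl alkene is (E).

Step 4
Reactants: 8 methyl (3R,4E)‑3‑(1‑cyanopropyl)‑2‑ethylhex‑4‑enoate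
Product: 9 (3R,4E)‑3‑(1‑cyanopropyl)‑2‑ethylhex‑4‑enoic acid
Conditions: LiOH, THF/MeOH/H2O, 40 °C; then 1 M HCl
Reagents that add atoms: lithium hydroxide, [Li+].[OH-]
Why: Saponification should cleave only the methyl ester, since the nitrile is inert to mild aqueous hydroxide and the one fixed stereocentre is not enolisable.

Step 5
Reactants: 10 (R)‑1‑phenylprop‑2‑en‑1‑ol
Product: 11 tert‑butyldimethyl{[(1R)‑1‑phenylprop‑2‑en‑1‑yl]oxy}silane
Conditions: t‑BuMe2SiCl, imidazole, DMF, rt
Reagents that add atoms: tert‑butyldimethylsilyl chloride, CC(C)(C)[Si](C)(C)Cl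
Why: Imidazole‑mediated silylation masks the alcohol for the metathesis and ylide steps without touching the stereocentre.

Step 6
Reactants: 11 silyl ether; 12 2‑ethylacrolein (2‑methylidenebutanal)
Product: 13 (2E,4R)‑4‑[(tert‑butyldimethylsilyl)oxy]‑2‑ethyl‑4‑phenylbut‑2‑enal
Conditions: second‑generation Hoveyda–Grubbs catalyst [RuCl2(H2IMes)(=CHC6H4‑2‑Oi‑Pr)] (5 mol %), CH2Cl2, 40 °C, excess 12
Reagents that add atoms: none
Why: Cross‑metathesis with a 1,1‑disubstituted enal should give the trisubstituted enal with the formyl group trans to the carbinol carbon (thermodynamic E‑selectivity), the geometry the later chair [3,3] shift requires.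

Step 7
Reactants: 13 (2E,4R)‑enal
Product: 14 tert‑butyl{[(1R,2E,4Z)‑3‑ethyl‑5‑iodo‑1‑phenylhexa‑2,4‑dien‑1‑yl]oxy}dimethylsilane
Conditions: EtPPh3I, n‑BuLi, THF, 0 °C; I2, −78 °C; NaN(SiMe3)2, −20 °C; then 13, −78 °C → rt
Reagents that add atoms: ethyltriphenylphosphonium iodide, CC[P+](c1ccccc1)(c1ccccc1)c1ccccc1.[I-]; iodine, II
Why: Stork–Zhao‑type Wittig olefination with the α‑iodo ylide should convert the aldehyde into the (Z)‑2‑iodoprop‑1‑enyl group (kinetic cis‑selectivity of a non‑stabilised ylide) while the (E)‑enal double bond is retained.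

Step 8
Reactants: 14 iodo diene silyl ether
Product: 15 (1R,2E,4Z)‑3‑ethyl‑5‑iodo‑1‑phenylhexa‑2,4‑dien‑1‑ol
Conditions: Bu4NF, THF, 0 °C
Reagents that add atoms: none
Why: Fluoride‑mediated desilylation frees the alcohol under conditions that neither ionise the doubly allylic benzylic C–O bond nor touch the vinyl iodide.

Step 9
Reactants: 9 (3R,4E)‑3‑(1‑cyanopropyl)‑2‑ethylhex‑4‑enoic acid; 15 (1R,2E,4Z)‑3‑ethyl‑5‑iodo‑1‑phenylhexa‑2,4‑dien‑1‑ol
Product: 16 (1R,2E,4Z)‑3‑ethyl‑5‑iodo‑1‑phenylhexa‑2,4‑dien‑1‑yl (3R,4E)‑3‑(1‑cyanopropyl)‑2‑ethylhex‑4‑enoate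
Conditions: DCC, DMAP (cat.), CH2Cl2, 0 °C → rt
Reagents that add atoms: none
Why: Steglich esterification acylates the carbinol oxygen with retention of the (R)‑configuration under neutral conditions; the α‑centre of the acid is of no consequence because it is planarised in step 10.

Step 10
Reactants: 16 dienyl ester
Product: 21 keto acid (3aR,4R,5S,7aR; C1/C3 epimers), via bis‑silyl ketene acetal 17 (not isolated), via silyl ester 18 (not isolated), via iodo acid nitrile 19 (not isolated), via cyclic ketimine 20 (not isolated)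
Conditions: LiN(i‑Pr)2 (2.3 equiv), Me3SiCl, Et3N, THF, −78 → 60 °C; MeOH; then PhH, (Me3Si)3SiH, AIBN (slow addition), 80 °C; then 1 M HCl, THF, rt
Reagents that add atoms: water, O
Why: Excess amide base converts the ester into the tetrasubstituted O‑silyl ketene acetal 17 (closed transition state of enolisation: the branched α‑substituent ends syn to the allylic oxygen, the ethyl group syn to OSiMe3; the nitrile arm is parked as its N‑silyl ketenimine), which undergoes the Ireland–Claisen [3,3]‑sigmatropic shift through a chair with the phenyl group equatorial, so that the (R)‑carbinol centre is relayed to both new quaternary centres C4 and C5 and the (E)‑styryl alkene appears in 18; methanol then frees acid nitrile 19. Iodine abstraction by the silyl radical gives the σ‑vinyl radical at C7, which closes the cyclohexene by 6‑exo‑trig addition to the propenyl group (bond C7–C7a); the resulting secondary radical at C1 closes the cyclopentane by 5‑exo‑dig addition to the nitrile carbon (future C2), and the iminyl radical takes hydrogen from the silane to give ketimine 20, hydrolysed on work‑up. Closest precedents are Ireland–Claisen constructions of vicinal quaternary carbons from α‑branched esters and hydride‑mediated vinyl‑radical cascades that end on a nitrile to deliver a cyclic ketone. C7a is set by the existing C3a and C4 centres: in the chair‑like transition state the nitrile‑bearing arm on C3a and the exocyclic carbon (future C1) on the forming C7a centre are both equatorial, because the alternatives place a carbon substituent syn‑diaxial to the axial ethyl group on C4 or on C5, and this gives the trans ring fusion. The step needs one ketene acetal geometry and chair over boat in the sigmatropic shift (secured by kinetic enolisation and the equatorial phenyl group) and ring closure faster than 1,5‑hydrogen transfer or reduction (secured by slow addition of the poor hydrogen donor (Me3Si)3SiH). C1 and C3 emerge as epimer mixtures and are corrected in step 11.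

Step 11
Reactants: 21 keto acid (C1/C3 epimers)
Product: 22 (1S,3S,3aR,4R,5S,7aR)‑3,4,5‑triethyl‑1,7‑dimethyl‑2‑oxo‑5‑[(E)‑2‑phenylethenyl]‑2,3,3a,4,5,7a‑hexahydro‑1H‑indene‑4‑carboxylic acid
Conditions: NaOMe, MeOH, rt; then 1 M HCl
Reagents that add atoms: none
Why: Base‑mediated enolisation (thermodynamic epimerisation) should convert the C1/C3 epimers into the isomer whose methyl and ethyl groups lie trans to the adjacent ring‑fusion C–C bonds, which is the target; no other stereocentre is enolisable.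

## Compound list

1 | but‑3‑enenitrile | C=CCC#N | starting material
2 | 2‑ethylbut‑3‑enenitrile (racemic) | C=CC(CC)C#N | intermediate
3 | (R)‑but‑3‑en‑2‑ol | C[C@@H](O)C=C | starting material
4 | (3E,5R)‑2‑ethyl‑5‑hydroxyhex‑3‑enenitrile (both C2 epimers) | C[C@@H](O)/C=C/C(CC)C#N | intermediate
5 | trimethyl orthobutyrate (1,1,1‑trimethoxybutane) | CCCC(OC)(OC)OC | starting material
6 | 1‑{[(2R,3E)‑5‑cyanohept‑3‑en‑2‑yl]oxy}‑1,1‑dimethoxybutane (mixed orthoester) | CCCC(OC)(OC)O[C@H](C)/C=C/C(CC)C#N | intermediate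
7 | 1‑{[(2R,3E)‑5‑cyanohept‑3‑en‑2‑yl]oxy}‑1‑methoxybut‑1‑ene (ketene acetal) | CCC=C(OC)O[C@H](C)/C=C/C(CC)C#N | intermediate
8 | methyl (3R,4E)‑3‑(1‑cyanopropyl)‑2‑ethylhex‑4‑enoate (epimers at C2 and at the cyanopropyl carbon) | COC(=O)C(CC)[C@H](/C=C/C)C(CC)C#N | intermediate
9 | (3R,4E)‑3‑(1‑cyanopropyl)‑2‑ethylhex‑4‑enoic acid (same epimer mixture) | OC(=O)C(CC)[C@H](/C=C/C)C(CC)C#N | intermediate
10 | (R)‑1‑phenylprop‑2‑en‑1‑ol | C=C[C@@H](O)c1ccccc1 | starting material
11 | tert‑butyldimethyl{[(1R)‑1‑phenylprop‑2‑en‑1‑yl]oxy}silane | C=C[C@@H](O[Si](C)(C)C(C)(C)C)c1ccccc1 | intermediate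
12 | 2‑ethylacrolein (2‑methylidenebutanal) | C=C(CC)C=O | starting material
13 | (2E,4R)‑4‑[(tert‑butyldimethylsilyl)oxy]‑2‑ethyl‑4‑phenylbut‑2‑enal | O=C/C(CC)=C/[C@@H](O[Si](C)(C)C(C)(C)C)c1ccccc1 | intermediate
14 | tert‑butyl{[(1R,2E,4Z)‑3‑ethyl‑5‑iodo‑1‑phenylhexa‑2,4‑dien‑1‑yl]oxy}dimethylsilane | C/C(I)=C/C(CC)=C/[C@@H](O[Si](C)(C)C(C)(C)C)c1ccccc1 | intermediate
15 | (1R,2E,4Z)‑3‑ethyl‑5‑iodo‑1‑phenylhexa‑2,4‑dien‑1‑ol | C/C(I)=C/C(CC)=C/[C@@H](O)c1ccccc1 | intermediate
16 | (1R,2E,4Z)‑3‑ethyl‑5‑iodo‑1‑phenylhexa‑2,4‑dien‑1‑yl (3R,4E)‑3‑(1‑cyanopropyl)‑2‑ethylhex‑4‑enoate | C/C(I)=C/C(CC)=C/[C@@H](OC(=O)C(CC)[C@H](/C=C/C)C(CC)C#N)c1ccccc1 | intermediate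
17 | O‑trimethylsilyl ketene acetal of 16 (ethyl syn to OSiMe3, branched carbon syn to the allylic oxygen) with the nitrile arm as its N‑trimethylsilyl ketenimine | C/C(I)=C/C(CC)=C/[C@@H](O/C(O[Si](C)(C)C)=C(/CC)[C@H](/C=C/C)C(CC)=C=N[Si](C)(C)C)c1ccccc1 | intermediate
18 | trimethylsilyl ester of 19 with the nitrile arm still as its N‑trimethylsilyl ketenimine ([3,3] product) | C/C(I)=C/[C@@](/C=C/c1ccccc1)(CC)[C@](CC)(C(=O)O[Si](C)(C)C)[C@H](/C=C/C)C(CC)=C=N[Si](C)(C)C | intermediate
19 | (4E)‑2‑[(2E)‑1‑(1‑cyanopropyl)but‑2‑en‑1‑yl]‑2,3‑diethyl‑3‑[(1Z)‑2‑iodoprop‑1‑en‑1‑yl]‑5‑phenylpent‑4‑enoic acid, configured at C2, C3 and the butenyl C1 as C4, C5 and C3a of the target | C/C(I)=C/[C@@](/C=C/c1ccccc1)(CC)[C@](CC)(C(=O)O)[C@H](/C=C/C)C(CC)C#N | intermediate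
20 | (3aR,4R,5S,7aR)‑3,4,5‑triethyl‑2‑imino‑1,7‑dimethyl‑5‑[(E)‑2‑phenylethenyl]‑2,3,3a,4,5,7a‑hexahydro‑1H‑indene‑4‑carboxylic acid (C1/C3 epimers) | CCC1C(=N)C(C)[C@@H]2C(C)=C[C@@](/C=C/c3ccccc3)(CC)[C@](CC)(C(=O)O)[C@H]21 | intermediate
21 | (3aR,4R,5S,7aR)‑3,4,5‑triethyl‑1,7‑dimethyl‑2‑oxo‑5‑[(E)‑2‑phenylethenyl]‑2,3,3a,4,5,7a‑hexahydro‑1H‑indene‑4‑carboxylic acid (C1/C3 epimers) | CCC1C(=O)C(C)[C@@H]2C(C)=C[C@@](/C=C/c3ccccc3)(CC)[C@](CC)(C(=O)O)[C@H]21 | intermediate
22 | (1S,3S,3aR,4R,5S,7aR)‑3,4,5‑triethyl‑1,7‑dimethyl‑2‑oxo‑5‑[(E)‑2‑phenylethenyl]‑2,3,3a,4,5,7a‑hexahydro‑1H‑indene‑4‑carboxylic acid | CC[C@@H]1C(=O)[C@@H](C)[C@@H]2C(C)=C[C@@](/C=C/c3ccccc3)(CC)[C@](CC)(C(=O)O)[C@H]21 | target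

## Step count and risks

Total step count: 11. Longest linear sequence: 7 steps (10 → 11 → 13 → 14 → 15 → 16 → 21 → 22; the branch from 1 is equally long).

Steps most likely to fail:

**Step 10.** After the [3,3] shift, the vinyl radical may be lost by 1,5‑hydrogen transfer or direct reduction before it adds to the unactivated propenyl group, and the secondary radical may be reduced before the slow nitrile closure. Incomplete control of ketene acetal geometry would also erode the configuration at C4. The fallback sets out from acid 9 and comes back at 21: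
- Cross‑metathesis of 9 with methyl methacrylate (second‑generation Hoveyda–Grubbs catalyst) would turn the propenyl terminus into an electron‑poor acceptor and give (3R,4E)‑3‑(1‑cyanopropyl)‑2‑ethyl‑6‑methoxy‑5‑methyl‑6‑oxohex‑4‑enoic acid F1.
- DCC/DMAP coupling with 15 gives the dienyl ester F2.
- The same Ireland–Claisen shift and methanol quench, now with isolation, gives the iodo enoate acid F3.
- Under (Me3Si)3SiH/AIBN the vinyl radical adds in a polarity‑matched 6‑exo closure to the methacrylate unit and gives the cyclohexene ester nitrile F4.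
- The five‑membered ring is then closed ionically: LiN(SiMe3)2 makes the ester enolate add to the nitrile (Thorpe‑type), and aqueous acid gives the β‑keto ester F5.
- LiCl in wet DMSO at 140 °C (Krapcho) removes the ester group and returns 21.

**Step 6.** Productive metathesis between the hindered allylic silyl ether and the 1,1‑disubstituted enal may be so slow that catalyst decomposition and double‑bond migration dominate. The fallback sets out from 11 and comes back at 13:
- Ozonolysis (O3, then PPh3) gives (2S)‑2‑[(tert‑butyldimethylsilyl)oxy]‑2‑phenylacetaldehyde F6, used at once.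
- Wittig reaction with ethyl 2‑(triphenylphosphoranylidene)butanoate (no added base, so the labile benzylic centre is not enolised) gives the (E)‑enoate F7.
- i‑Bu2AlH reduction gives the allylic alcohol F8, and MnO2 oxidation gives 13.

**Step 2.** Cross‑metathesis of two allylically branched partners may be unselective (homodimers, E/Z mixture) and the double bond may migrate into conjugation with the nitrile. The fallback sets out from 1 and 3 and comes back at 4:
- Cross‑metathesis of the unbranched nitrile 1 with 3, a better‑matched pair, gives (3E,5R)‑5‑hydroxyhex‑3‑enenitrile F9.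
- Its alkoxide/nitrile dianion (LiN(i‑Pr)2, two equivalents) is ethylated at the α‑carbon with iodoethane to give 4.

Further compounds
F1 | step 10 | (3R,4E)‑3‑(1‑cyanopropyl)‑2‑ethyl‑6‑methoxy‑5‑methyl‑6‑oxohex‑4‑enoic acid | OC(=O)C(CC)[C@H](/C=C(\C)C(=O)OC)C(CC)C#N
F2 | step 10 | (1R,2E,4Z)‑3‑ethyl‑5‑iodo‑1‑phenylhexa‑2,4‑dien‑1‑yl ester of F1 | C/C(I)=C/C(CC)=C/[C@@H](OC(=O)C(CC)[C@H](/C=C(\C)C(=O)OC)C(CC)C#N)c1ccccc1
F3 | step 10 | [3,3] product of F2: 2,3‑diethyl‑3‑[(1Z)‑2‑iodoprop‑1‑en‑1‑yl]‑5‑phenylpent‑4‑enoic acid bearing at C2 the 1‑(1‑cyanopropyl)‑3‑(methoxycarbonyl)but‑2‑en‑1‑yl group, configured as 19 | C/C(I)=C/[C@@](/C=C/c1ccccc1)(CC)[C@](CC)(C(=O)O)[C@H](/C=C(\C)C(=O)OC)C(CC)C#N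
F4 | step 10 | cyclohexene acid from F3 with a 1‑(methoxycarbonyl)ethyl group at the future C7a and a 1‑cyanopropyl group at the future C3a, trans | COC(=O)C(C)[C@@H]1C(C)=C[C@@](/C=C/c2ccccc2)(CC)[C@](CC)(C(=O)O)[C@H]1C(CC)C#N
F5 | step 10 | 1‑(methoxycarbonyl) derivative of 21 (β‑keto ester at C1) | CCC1C(=O)C(C)(C(=O)OC)[C@@H]2C(C)=C[C@@](/C=C/c3ccccc3)(CC)[C@](CC)(C(=O)O)[C@H]21
F6 | step 6 | (2S)‑2‑[(tert‑butyldimethylsilyl)oxy]‑2‑phenylacetaldehyde | O=C[C@@H](O[Si](C)(C)C(C)(C)C)c1ccccc1
F7 | step 6 | ethyl (2E,4R)‑4‑[(tert‑butyldimethylsilyl)oxy]‑2‑ethyl‑4‑phenylbut‑2‑enoate | CCOC(=O)/C(CC)=C/[C@@H](O[Si](C)(C)C(C)(C)C)c1ccccc1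
F8 | step 6 | (2E,4R)‑4‑[(tert‑butyldimethylsilyl)oxy]‑2‑ethyl‑4‑phenylbut‑2‑en‑1‑ol | OC/C(CC)=C/[C@@H](O[Si](C)(C)C(C)(C)C)c1ccccc1
F9 | step 2 | (3E,5R)‑5‑hydroxyhex‑3‑enenitrile | C[C@@H](O)/C=C/CC#N
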